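**Strategy.** Ring C is cut at C3–C4 and O1–C2. The phenol oxygen O1 and the ketone carbon C4 sit on neighbouring carbons (C8a, C4a) of ring A, so both belong to one salicylaldehyde, while C2–C3 with ring B is an arylacetylene. In a single flask, a chelation-assisted rhodium hydroacylation adds the aldehyde C–H across the alkyne (C3–C4, giving an (E)-2'-hydroxychalcone), and a chiral cinchona thiourea then closes O1–C2 by oxa-Michael addition and sets C2 as (S). The precursors are 2-hydroxy-4,6-dimethoxy-3-prenylbenzaldehyde and the TBS ether of 5-ethynyl-2-methoxyphenol, each made in two steps.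

Key step: step 5

Remarks on the chemistry: the target is read as the (2S)-flavanone, and chroman numbering is used (O1, C2, C3, C4, C4a, C5 to C8, C8a). The thiourea is defined as the pseudoenantiomer, quinine- or quinidine-derived, that gives the (2S) sense of ring closure.

Step 1
Reactants: 1 3,5-dimethoxyphenol; 2 prenyl bromide (1-bromo-3-methylbut-2-ene)
Product: 3 3,5-dimethoxy-2-(3-methylbut-2-en-1-yl)phenol
Conditions: NaH, toluene, 0 °C to rt
Reagents that add atoms: none
Why: In toluene the sodium phenoxide reacts as a tight ion pair and should be alkylated on carbon at one of the two equivalent ortho positions by SN2 attack on the primary bromide (ortho-selective phenoxide C-alkylation).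

Step 2
Reactants: 3 3,5-dimethoxy-2-(3-methylbut-2-en-1-yl)phenol
Product: 4 2-hydroxy-4,6-dimethoxy-3-(3-methylbut-2-en-1-yl)benzaldehyde
Conditions: MgCl2, Et3N, (CH2O)n, MeCN, reflux; then 1 M HCl
Reagents that add atoms: paraformaldehyde (formaldehyde source), C=O
Why: Casnati–Skattebøl ortho-formylation, in which the magnesium phenoxide delivers coordinated formaldehyde to the only free ortho carbon and a second formaldehyde takes hydride from the benzylic alkoxide to give the salicylaldehyde; the prenyl alkene should be inert.

Step 3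
Reactants: 5 isovanillin (3-hydroxy-4-methoxybenzaldehyde)
Product: 6 3-(tert-butyldimethylsilyloxy)-4-methoxybenzaldehyde
Conditions: TBSCl, imidazole, DMF, rt
Reagents that add atoms: tert-butyldimethylsilyl chloride (TBSCl), CC(C)(C)[Si](C)(C)Cl
Why: Standard imidazole-promoted silylation of the phenol, so that step 5 sees only the one phenol needed for rhodium chelation and for the bifunctional catalyst.

Step 4
Reactants: 6 3-(tert-butyldimethylsilyloxy)-4-methoxybenzaldehyde
Product: 7 tert-butyl(5-ethynyl-2-methoxyphenoxy)dimethylsilane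
Conditions: TMSCHN2, LiN(iPr)2, THF, −78 °C to rt; then H2O
Reagents that add atoms: trimethylsilyldiazomethane (TMSCHN2), C[Si](C)(C)C=[N+]=[N-]
Why: Colvin homologation, in which lithiated trimethylsilyldiazomethane adds to the aldehyde, Peterson-type loss of silanolate gives a diazoalkene, and loss of N2 with a 1,2-hydride shift gives the terminal alkyne without the carbonate/methanol conditions that would cleave the aryl silyl ether.

Step 5
Reactants: 4 2-hydroxy-4,6-dimethoxy-3-(3-methylbut-2-en-1-yl)benzaldehyde; 7 tert-butyl(5-ethynyl-2-methoxyphenoxy)dimethylsilane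
Product: 9 (2S)-2-[3-(tert-butyldimethylsilyloxy)-4-methoxyphenyl]-5,7-dimethoxy-8-(3-methylbut-2-en-1-yl)chroman-4-one, via chalcone 8 (not isolated)
Conditions: [RhCl(cod)]2 (2.5 mol %), 1,1'-bis(diphenylphosphino)ferrocene (5 mol %), Na2CO3 (5 mol %), toluene, 80 °C; then filtration through Celite, N-[3,5-bis(trifluoromethyl)phenyl]-N'-(9-deoxy-epi-quinin-9-yl or 9-deoxy-epi-quinidin-9-yl)thiourea (10 mol %, the pseudoenantiomer that furnishes the 2S flavanone), toluene, 0 °C to rt
Reagents that add atoms: none
Why: The rhodium phenoxide of 4 inserts into the aldehyde C–H bond to give a five-membered acyl(hydrido)rhodium chelate that resists decarbonylation; syn hydrometalation of alkyne 7 with rhodium on the unsubstituted carbon, then C–C reductive elimination, forges C3–C4 and releases the (E)-2'-hydroxychalcone 8. The closest known reaction type is the chelation-assisted rhodium-catalysed hydroacylation of alkynes with salicylaldehydes, including its one-pot coupling to an oxa-Michael closure that gives chroman-4-ones. The bifunctional cinchona thiourea then closes ring C by a 6-endo-trig intramolecular oxa-Michael addition that forms O1–C2, a known asymmetric cyclisation type for 2'-hydroxychalcones. The new stereocentre C2 is under catalyst control: the thiourea binds the enone carbonyl, the quinuclidine nitrogen holds the phenol, and the oxygen is delivered to one face of the β-carbon to give the (2S) product. The step needs linear regioselectivity in the alkyne insertion (steric bias of the terminal alkyne, with the aryl group directing the acyl group to the distal carbon), chemoselectivity for the alkyne over the trisubstituted prenyl alkene (too hindered to insert), and kinetic control of the ring closure (base removed by filtration and low temperature, to suppress racemic background closure and retro-oxa-Michael opening).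

Step 6
Reactants: 9 (2S)-2-[3-(tert-butyldimethylsilyloxy)-4-methoxyphenyl]-5,7-dimethoxy-8-(3-methylbut-2-en-1-yl)chroman-4-one
Product: 10 (2S)-2-(3-hydroxy-4-methoxyphenyl)-5,7-dimethoxy-8-(3-methylbut-2-en-1-yl)chroman-4-one
Conditions: Bu4NF, AcOH, THF, 0 °C
Reagents that add atoms: none
Why: Fluoride-mediated desilylation of the aryl silyl ether; buffering with acetic acid should prevent opening of ring C by enolisation and β-elimination, so C2 is not scrambled.

**Compound list**

1 | 3,5-dimethoxyphenol | COc1cc(O)cc(OC)c1 | starting material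
2 | prenyl bromide (1-bromo-3-methylbut-2-ene) | CC(C)=CCBr | starting material
3 | 3,5-dimethoxy-2-(3-methylbut-2-en-1-yl)phenol | COc1cc(OC)c(CC=C(C)C)c(O)c1 | intermediate
4 | 2-hydroxy-4,6-dimethoxy-3-(3-methylbut-2-en-1-yl)benzaldehyde | COc1cc(OC)c(CC=C(C)C)c(O)c1C=O | intermediate
5 | isovanillin (3-hydroxy-4-methoxybenzaldehyde) | COc1ccc(C=O)cc1O | starting material
6 | 3-(tert-butyldimethylsilyloxy)-4-methoxybenzaldehyde | COc1ccc(C=O)cc1O[Si](C)(C)C(C)(C)C | intermediate
7 | tert-butyl(5-ethynyl-2-methoxyphenoxy)dimethylsilane | COc1ccc(C#C)cc1O[Si](C)(C)C(C)(C)C | intermediate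
8 | (E)-3-[3-(tert-butyldimethylsilyloxy)-4-methoxyphenyl]-1-[2-hydroxy-4,6-dimethoxy-3-(3-methylbut-2-en-1-yl)phenyl]prop-2-en-1-one (chalcone, formed in the flask, not isolated) | COc1ccc(/C=C/C(=O)c2c(OC)cc(OC)c(CC=C(C)C)c2O)cc1O[Si](C)(C)C(C)(C)C | intermediate
9 | (2S)-2-[3-(tert-butyldimethylsilyloxy)-4-methoxyphenyl]-5,7-dimethoxy-8-(3-methylbut-2-en-1-yl)chroman-4-one | COc1ccc([C@@H]2CC(=O)c3c(OC)cc(OC)c(CC=C(C)C)c3O2)cc1O[Si](C)(C)C(C)(C)C | intermediate
10 | (2S)-2-(3-hydroxy-4-methoxyphenyl)-5,7-dimethoxy-8-(3-methylbut-2-en-1-yl)chroman-4-one | COc1ccc([C@@H]2CC(=O)c3c(OC)cc(OC)c(CC=C(C)C)c3O2)cc1O | target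

Total steps: 6. Longest linear sequence: 4 steps (1, 2, 5, 6 or 3, 4, 5, 6).

**Steps most likely to fail**

Step 5. The alkyne may insert the other way round, placing the acyl group on the aryl-bearing carbon, or may oligomerise at rhodium. The ring closure may show poor facial discrimination, or enantiopurity may erode through reversible ring opening and racemic background closure. The fallback is the classical chalcone route followed by kinetic resolution; it sets out from 4 and 5 and comes back to the route at 10. Addition of excess MeMgBr to 4 in THF at 0 °C should give 1-[2-hydroxy-4,6-dimethoxy-3-(3-methylbut-2-en-1-yl)phenyl]ethanol F1. This acid-sensitive carbinol is oxidised crude with MnO2 in CH2Cl2 to 1-[2-hydroxy-4,6-dimethoxy-3-(3-methylbut-2-en-1-yl)phenyl]ethanone F2. Claisen–Schmidt condensation of F2 with isovanillin 5 (KOH, EtOH, rt) should give the free chalcone (E)-3-(3-hydroxy-4-methoxyphenyl)-1-[2-hydroxy-4,6-dimethoxy-3-(3-methylbut-2-en-1-yl)phenyl]prop-2-en-1-one F3. NaOAc in refluxing EtOH closes it to the racemic flavanone F4. Asymmetric transfer hydrogenation with [Cp*RhCl((R,R)-TsDPEN)] and HCO2H/Et3N in EtOAc is stopped near half conversion. By analogy with simple flavanones it should reduce the (2R)-ketone to the cis-(2R,4R)-flavan-4-ol F5 and leave (2S)-10, which is separated by chromatography.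

Step 1. O-alkylation, attack at the para carbon between the two methoxy groups, and double alkylation may compete with ortho C-alkylation. The fallback sets out from 1 and comes back at 3. O-Allylation of 1 with tert-butyl (2-methylbut-3-en-2-yl) carbonate and Pd(PPh3)4 in THF at 0 °C should give the tertiary ether 1,3-dimethoxy-5-[(2-methylbut-3-en-2-yl)oxy]benzene F6. Aromatic Claisen rearrangement of F6 (N,N-diethylaniline, about 140 °C) transfers the allyl unit with allylic inversion to the ortho carbon only and gives 3.

Step 2. Formaldehyde may attack the very electron-rich carbon between the two methoxy groups (hydroxymethylation, diarylmethane formation) instead of being delivered ortho to the phenol. The fallback sets out from 3 and comes back at 4. MOMCl and iPr2NEt in CH2Cl2 give 1,5-dimethoxy-3-(methoxymethoxy)-2-(3-methylbut-2-en-1-yl)benzene F7. Directed ortho-lithiation (n-BuLi, TMEDA, THF, 0 °C) at the carbon between OMOM and OMe, then DMF, gives 4,6-dimethoxy-2-(methoxymethoxy)-3-(3-methylbut-2-en-1-yl)benzaldehyde F8. Brief treatment with HCl in MeOH at rt removes the acetal and gives 4.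

**Further compounds**

F1 | step 5 | 1-[2-hydroxy-4,6-dimethoxy-3-(3-methylbut-2-en-1-yl)phenyl]ethanol (racemic) | COc1cc(OC)c(CC=C(C)C)c(O)c1C(C)O
F2 | step 5 | 1-[2-hydroxy-4,6-dimethoxy-3-(3-methylbut-2-en-1-yl)phenyl]ethanone | COc1cc(OC)c(CC=C(C)C)c(O)c1C(C)=O
F3 | step 5 | (E)-3-(3-hydroxy-4-methoxyphenyl)-1-[2-hydroxy-4,6-dimethoxy-3-(3-methylbut-2-en-1-yl)phenyl]prop-2-en-1-one | COc1ccc(/C=C/C(=O)c2c(OC)cc(OC)c(CC=C(C)C)c2O)cc1O
F4 | step 5 | racemic 2-(3-hydroxy-4-methoxyphenyl)-5,7-dimethoxy-8-(3-methylbut-2-en-1-yl)chroman-4-one | COc1ccc(C2CC(=O)c3c(OC)cc(OC)c(CC=C(C)C)c3O2)cc1O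
F5 | step 5 | (2R,4R)-2-(3-hydroxy-4-methoxyphenyl)-5,7-dimethoxy-8-(3-methylbut-2-en-1-yl)chroman-4-ol | COc1ccc([C@H]2C[C@@H](O)c3c(OC)cc(OC)c(CC=C(C)C)c3O2)cc1O
F6 | step 1 | 1,3-dimethoxy-5-[(2-methylbut-3-en-2-yl)oxy]benzene | COc1cc(OC)cc(OC(C)(C)C=C)c1
F7 | step 2 | 1,5-dimethoxy-3-(methoxymethoxy)-2-(3-methylbut-2-en-1-yl)benzene | COCOc1cc(OC)cc(OC)c1CC=C(C)C
F8 | step 2 | 4,6-dimethoxy-2-(methoxymethoxy)-3-(3-methylbut-2-en-1-yl)benzaldehyde | COCOc1c(C=O)c(OC)cc(OC)c1CC=C(C)C
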